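The constants here must be read from the earlier runs, and these are the flasks they serve.

| flask | starting material | partner | temperature | remark | time |
|---|---|---|---|---|---|
| Tuesday's | 20 mM | 16 mM | −25 °C | run made earlier |  |
| Saturday's | 20 mM | 8 mM | −14 °C | run made earlier |  |
| Monday's | 20 mM | 12 mM | −25 °C | run made earlier |  |
| Sunday's | 40 mM | 16 mM | −14 °C | run made earlier |  |
| teal | 20 mM (fed, over 4.0 d) | 16.0 mM | −20 °C | all else is in the flask from the start; the feed brings no volume worth counting | 25 d |
| ochre | 20 mM | 16.0 mM (in portions, 5, over 15 d) | −20 °C | first portion at the start, last at 15 d | 25 d |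
| amber | 20 mM | 16.0 mM (fed, over 15 d) |  | the addition at −50 °C, then warmed to −20 °C; the feed brings no volume worth counting | 25 d |
| red | 20 mM | 16.0 mM | −20 °C | everything together at the start | 25 d |
| blue | 20 mM | 16.0 mM (fed, over 15 d) | −20 °C | all else is in the flask from the start; the feed brings no volume worth counting | 25 d |

- Tuesday's (time / d: target / %, side product / %): 5.00: 58, 4; 10.0: 52, 8; 15.0: 49, 8; 20.0: 43, 8; 25.0: 39, 7
- Saturday's (time / d: target / %, side product / %): 2.08: 26, 3; 4.00: 21, 1; 8.00: 12, 0; 12.0: 6, 1; 25.0: 3, 0
- Monday's (time / d: target / %, side product / %): 5.00: 44, 3; 10.0: 42, 5; 15.0: 38, 4; 20.0: 33, 6; 25.0: 28, 5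
- Sunday's (time / d: target / %, side product / %): 2.00: 25, 6; 6.00: 14, 4; 12.0: 3, 2; 20.0: 1, 2; 25.0: 0, 4

(scatter of a reading: 1.5 percentage points)

- a reading or a percentage of target counts all its forms, free or not

- the flask with the highest share of target in target plus side product ("all alike" if they lie within 1.5 percentage points) (teal / ochre / amber / red / blue / all alike)
- share of target in target plus side product at the end, teal
- share of target in target plus side product at the end, ochre
- share of target in target plus side product at the end, amber
- share of target in target plus side product at the end, red
- share of target in target plus side product at the end, blue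

Where does the partner go? It is the limiting reagent, 16.0 mM against 20 mM of starting material. In Tuesday's run, target falls from 58% at 5.00 d to 39% at 25.0 d, a read loss constant of 0.0198 d⁻¹. Carried back to the start, this gives 64.0% target. With the side product reading of 8% counted for two partners, the balance reads 80.0%, against the 80.0% the partner allows.

How does side product depend on partner? Side product in mM over [partner]² at the start reads 0.00625 mM⁻¹ on Tuesday and 0.00694 mM⁻¹ on Monday, so these two readings point to roughly second order in partner. If each portion is used before the next comes, equal portions divide Tuesday's side product reading by their number, which puts ochre near 1.60% in this reckoning. This reckoning takes blue's steady feed to hold [partner] lower still.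

How much target survives? Saturday's run reads 0.148 d⁻¹ at −14 °C. Interpolating the logarithm over temperature gives 0.0494 d⁻¹, the loss constant of target at the flask temperature. Its half-life of 14.0 d is shorter than the 25 d run. This reckoning, with Tuesday's side product reading, puts red at 18.6% target, a share of 69.9%. Target made evenly during blue's feed is reckoned to survive at 43.1%, giving 34.5%. With the same survival taken for ochre's portions, ochre's share comes to about 95.6%, and this reckoning's choice is blue.

The forecast names blue, with teal 66%, ochre 94%, amber 85%, red 70% and blue 95%, saying of blue and ochre that “partner stays low”.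

The simulation gives blue, with teal 76.9%, ochre 95.0%, amber 92.6%, red 71.9% and blue 99.2%.

    starting material + 2 partner → side product (k = 4.92 M⁻² min⁻¹, Ea = 47.0 kJ mol⁻¹)
    target → over-reaction product (k = 3.62 × 10⁻⁵ min⁻¹, Ea = 99.0 kJ mol⁻¹)
    starting material + partner → target (k = 0.323 M⁻¹ min⁻¹, Ea = 52.0 kJ mol⁻¹)
    partner + target ⇌ idle adduct, settled at all times (K = 15.0 M⁻¹, ΔH = −33.0 kJ mol⁻¹)
    2 partner → homo dimer (k = 0.0116 M⁻¹ min⁻¹, Ea = 47.0 kJ mol⁻¹)
    (constants at −20 °C)

Blue run at −35 °C takes the same reckoning. Carried down from the flask temperature, the loss constant becomes 0.00320 d⁻¹, and the half-life of 217 d is longer than the run. Target made evenly during the feed is then reckoned to survive at 94.6%, which gives 75.7%. That neighbour flask holds 73.7% target at 25.0 d, beside 1.05% side product, for a share of 98.6%.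

(The numbers in the tables come from a simulation with constants of no real substance.)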